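The runs were computed on assumed constants, noise included.

**The task.** 5 questions stood open on 4 flasks that differ in temperature alone, green being switched once.

in all of them: J 0.5 mol%
- delta: L 2 mM; D 1.7 equiv; temperature 55 °C; run made earlier
- gamma: L 2 mM; D 3.8 equiv; temperature 75 °C; run made earlier
- alpha: L 3 mM; D 2.5 equiv; temperature 55 °C; run made earlier
- green: L 2.0 mM; D 2.50 equiv; at 90 °C until 1.0 min, from then on at 60 °C; time 5.0 min
- grey: L 2.0 mM; D 2.50 equiv; temperature 90 °C; time 5.0 min
- teal: L 2.0 mM; D 2.50 equiv; temperature 75 °C; time 5.0 min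
- red: L 2.0 mM; D 2.50 equiv; temperature 60 °C; time 5.0 min

1. the flask with the highest amount of E, in percent of the L charged ("all alike" if they lie within 1.5 percentage points) (green / grey / teal / red / all alike)
2. final E, as a percentage of the L charged, in green
3. final E, as a percentage of the L charged, in grey
4. final E, as a percentage of the L charged, in teal
5. final E, as a percentage of the L charged, in red

| run | time / min | E / % |
|---|---|---|
| delta | 2.00 | 46.0 |
| delta | 4.00 | 69.1 |
| delta | 8.00 | 86.5 |
| delta | 25.0 | 88.8 |
| gamma | 1.00 | 56.0 |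
| gamma | 3.00 | 83.1 |
| gamma | 5.00 | 85.4 |
| gamma | 8.00 | 86.4 |
| alpha | 2.00 | 80.8 |
| alpha | 4.00 | 93.7 |
| alpha | 8.00 | 93.7 |
| alpha | 25.0 | 93.4 |

(readings scatter by 0.5 percentage points)



**The puzzle.** I called r the part of the charge not in E per part in E at the last reading. It was 0.126 in delta and 0.0707 in alpha. So alpha, with 3 mM of L, lost less than delta, with 2 mM, though a loss feeding on L should grow with it.

**My reckoning.** I guessed that the loss was L meeting E, and I took the binding of L to J as a fast step in balance. E is then made at a rate going with c(L)·c(D)·c(J) and lost at a rate going with c(L)·c(E), so c(L) cancels. Since c(E) grows with the charge, r should go as 1/B, with B = c(D)·c(J)/c(L) at the start. B was 0.0170 mM in delta, 0.0375 mM in alpha and 0.0380 mM in gamma.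

The product r·B gave 0.00214 mM in delta and 0.00265 mM in alpha, a factor 1.24 apart, where r stood a factor 1.78 apart the other way, so the larger B of alpha clears the puzzle. In gamma, at 75 °C, it gave 0.00598 mM. This product is the loss number W, a kind of selectivity factor. Between 55 °C and 75 °C it rose by a factor 2.50.

With B = 0.0250 mM in the new flasks, and assuming plateaus by 5.0 min, I carried W over from gamma. Red lies as far below 75 °C as grey lies above it, a gap of 3/4 of the step from 55 °C to 75 °C, so I took W to change across that gap by a factor 1.99. Red had r = 0.121, so E = 89.2%. Teal had E = 80.7%. Grey had r = 0.475, so E = 67.8%.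

For green I took the loss to go with the square of conversion, as my reckoning has it. I assumed a conversion of 0.5 in the hot period, which put 0.250 of the loss at 90 °C. That gave E = 82.7%.

**The forecast.** It named red, with green 74.5% (70% to 79%), grey 72% (67% to 77%), teal 80% (77% to 83.5%) and red 83.5% (79% to 88%). Its ground was that “a side reaction also consumes L and then E simply stops”. My grey stood lower than its grey, and my green higher than its green.

**The result.** Red gave the most E, 88.5%, then green 81.6%, teal 78.8% and grey 60.2%.

    L + J ⇌ J + Z (K = 2.10, k = 29000 L mol⁻¹ s⁻¹, Ea = 33.0 kJ mol⁻¹, ΔH = −37.0 kJ mol⁻¹)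
    J + Z ⇌ X (K = 1400 L mol⁻¹, k = 8930 L mol⁻¹ s⁻¹, Ea = 37.0 kJ mol⁻¹, ΔH = −59.0 kJ mol⁻¹)
    D + X → J + E (k = 617 L mol⁻¹ s⁻¹, Ea = 48.0 kJ mol⁻¹)
    L + E → G (k = 1.69 L mol⁻¹ s⁻¹, Ea = 37.0 kJ mol⁻¹)
    (constants at 60 °C)

**Next flask.** Read from the results, W was 0.00673 mM in teal, against 0.00598 mM from gamma at that temperature. In grey it was 0.0165 mM, above the 0.0119 mM I had carried. The neighbour flask is grey with 3.4 mM of L, which raised B to 0.0425 mM. Grey's W then gave r = 0.388, so E = 72.0%. The neighbour flask gave 70.4%.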